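Ring A of the target is a benzene carrying O1 on C7a and C3 on C3a, so the O1–C2–C3 unit can act as the three-atom tether of a 1,6-diyne. Everything rests on cutting ring A into three alkynes: an ynol ether on O1, a terminal alkyne on C3 and methyl pent-4-ynoate. One rhodium-catalysed [2+2+2] cyclotrimerisation then forms C3a–C7a, C4–C5 and C6–C7 and closes ring A and the dihydrofuran ring together. Its precursor is an open-chain anti ether with both stereocentres already set by an allenylzinc addition; a triethylsilyl group on the ynol ether terminus directs the ester chain to C5 and is later exchanged for the C7 methoxy group.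

Key step: step 8

Remark: atoms are numbered as in 2,3-dihydro-1-benzofuran (O1, C2, C3, C3a, C4 to C7, C7a); the terminal alkyne of the tether is carried as its C-SiMe3 derivative until step 7, because the strongly basic ynol ether synthesis would otherwise metalate and silylate it.

Step 1
Reactants: 1 syringaldehyde
Product: 2 4-(benzyloxy)-3,5-dimethoxybenzaldehyde
Conditions: BnBr, K2CO3, DMF, 60 °C
Reagents that add atoms: benzyl bromide, BrCc1ccccc1
Why: Williamson ether synthesis on the phenoxide installs a phenol protecting group that should survive hydride, alkyllithium, carbonate and fluoride and is removed last under neutral conditions.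

Step 2
Reactants: 3 methyl (tert-butyldimethylsilyloxy)acetate; 4 ethynyltrimethylsilane
Product: 6 1-(tert-butyldimethylsilyloxy)-4-(trimethylsilyl)but-3-yn-2-one, via lithium acetylide 5 (not isolated)
Conditions: 4, n-BuLi, THF, −78 °C; BF3·OEt2; then 3, −78 °C
Reagents that add atoms: none
Why: Acylation of a lithium acetylide by an ester in the presence of BF3·OEt2 should stop at the alkynyl ketone, because the tetrahedral adduct does not collapse at −78 °C.

Step 3
Reactants: 6 1-(tert-butyldimethylsilyloxy)-4-(trimethylsilyl)but-3-yn-2-one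
Product: 7 (S)-1-(tert-butyldimethylsilyloxy)-4-(trimethylsilyl)but-3-yn-2-ol
Conditions: Ru[(R,R)-TsDPEN](p-cymene) (1 mol%), i-PrOH, rt
Reagents that add atoms: none
Why: Noyori asymmetric transfer hydrogenation of an alkynyl ketone, in which the alkyne plays the part of the aryl group in the transition state, so the (R,R) catalyst should deliver hydride to the face that gives the (S) carbinol.

Step 4
Reactants: 7 (S)-1-(tert-butyldimethylsilyloxy)-4-(trimethylsilyl)but-3-yn-2-ol
Product: 8 (S)-1-(tert-butyldimethylsilyloxy)-4-(trimethylsilyl)but-3-yn-2-yl methanesulfonate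
Conditions: MsCl, Et3N, CH2Cl2, −78 to 0 °C
Reagents that add atoms: methanesulfonyl chloride, CS(=O)(=O)Cl
Why: O-sulfonylation leaves the stereocentre untouched and provides the leaving group for the SN2′ displacement.

Step 5
Reactants: 8 (S)-mesylate; 2 4-(benzyloxy)-3,5-dimethoxybenzaldehyde
Product: 10 (1S,2R)-1-[4-(benzyloxy)-3,5-dimethoxyphenyl]-2-[(tert-butyldimethylsilyloxy)methyl]-4-(trimethylsilyl)but-3-yn-1-ol, via allenylzinc reagent 9 (not isolated)
Conditions: Pd(OAc)2 (5 mol%), PPh3 (5 mol%), Et2Zn (3 equiv), THF, −78 to −20 °C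
Reagents that add atoms: none
Why: Marshall propargylation: zerovalent palladium displaces the mesylate anti (SN2′), transmetalation gives the (aS)-allenylzinc 9, and this adds to the aldehyde through a closed transition state on the zinc-bearing face, so the future C3 is set as (R) by chirality transfer with net inversion and the future C2 is set as (S) because the aryl group turns away from the CH2OTBS group (anti adduct).

Step 6
Reactants: 10 anti homopropargylic alcohol; 11 trichloroethylene
Product: 14 triethylsilylethynyl ether of 10, via dichlorovinyl ether 12 (not isolated), via lithium alkynyl ether 13 (not isolated)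
Conditions: KH, THF, 0 °C; Cl2C=CHCl, −50 °C to rt; n-BuLi (2.5 equiv), −78 to −40 °C; Et3SiCl, −78 °C to rt
Reagents that add atoms: chlorotriethylsilane, CC[Si](Cl)(CC)CC
Why: Greene ynol ether synthesis: the potassium alkoxide adds to dichloroacetylene formed from trichloroethylene, n-BuLi eliminates HCl and exchanges the remaining chlorine for lithium, and the lithium alkynyl ether is silylated at carbon, while the C-SiMe3 cap keeps the other alkyne out of the metalation.

Step 7
Reactants: 14 doubly silylated diyne
Product: 15 triethylsilylethynyl ether of (1S,2R)-1-[4-(benzyloxy)-3,5-dimethoxyphenyl]-2-[(tert-butyldimethylsilyloxy)methyl]but-3-yn-1-ol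
Conditions: K2CO3 (0.2 equiv), MeOH/THF, 0 °C
Reagents that add atoms: none
Why: Base-catalysed methanolysis should remove the small SiMe3 group from the alkyl-substituted alkyne well before the bulkier SiEt3 group of the ynol ether, and the ynol ether itself is stable to base.

Step 8
Reactants: 15 tethered 1,6-diyne; 16 methyl pent-4-ynoate
Product: 17 methyl 3-[(2S,3R)-2-[4-(benzyloxy)-3,5-dimethoxyphenyl]-3-[(tert-butyldimethylsilyloxy)methyl]-7-(triethylsilyl)-2,3-dihydro-1-benzofuran-5-yl]propanoate
Conditions: RhCl(PPh3)3 (10 mol%), 16 (4 equiv), toluene, 25–40 °C, 15 added over 6 h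
Reagents that add atoms: none
Why: Proposed new method: RhCl(PPh3)3 should bind the silyl ynol ether and the terminal alkyne of 15 and couple them oxidatively to a rhodacyclopentadiene (C3a–C7a formed), into which alkyne 16 inserts before reductive elimination releases the arene (C4–C5 and C6–C7 formed). The closest known reactions are rhodium-catalysed [2+2+2] cyclotrimerisations of 1,6-diynes with terminal alkynes, including ynamide-tethered diynes that give indolines and aryl alkynyl ethers that give dibenzofurans; an alkyl ynol ether tether is not precedented. The dihydrofuran ring closes in the oxidative coupling, for which the three-atom C3–C2–O1 tether gives the favoured five-membered fusion, and ring A closes by alkyne insertion and C–C reductive elimination. No stereocentre is created, and C2 and C3 lie on the tether away from the reacting carbons, so their configuration should be carried through unchanged. Regioselectivity of the outside alkyne is needed and is secured by the bulky SiEt3 group, which makes 16 turn its unsubstituted carbon toward C7 so that the chain ends on C5; self-trimerisation is suppressed by slow addition of 15 to excess 16. The temperature is kept at or below 40 °C because benzylic alkynyl ethers rearrange sigmatropically on heating.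

Step 9
Reactants: 17 7-triethylsilyl dihydrobenzofuran
Product: 18 methyl 3-[(2S,3R)-2-[4-(benzyloxy)-3,5-dimethoxyphenyl]-3-[(tert-butyldimethylsilyloxy)methyl]-7-iodo-2,3-dihydro-1-benzofuran-5-yl]propanoate
Conditions: ICl (1.05 equiv), CH2Cl2, −78 °C
Reagents that add atoms: iodine monochloride, ClI
Why: Electrophilic ipso iododesilylation is favoured at C7 by the ortho O1 and by β-silicon stabilisation of the arenium ion, so one equivalent of ICl at low temperature should react there before it attacks the hindered C–H positions of ring B.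

Step 10
Reactants: 18 aryl iodide
Product: 19 methyl 3-[(2S,3R)-2-[4-(benzyloxy)-3,5-dimethoxyphenyl]-3-[(tert-butyldimethylsilyloxy)methyl]-7-methoxy-2,3-dihydro-1-benzofuran-5-yl]propanoate
Conditions: CuI (10 mol%), 3,4,7,8-tetramethyl-1,10-phenanthroline (20 mol%), Cs2CO3, MeOH, toluene, 80 °C
Reagents that add atoms: methanol, CO
Why: Ullmann-type copper-catalysed C–O coupling of an aryl iodide with an alcohol; the methyl ester is invariant to methanolysis and neither stereocentre carries an acidic hydrogen.

Step 11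
Reactants: 19 silyl ether
Product: 20 methyl 3-[(2S,3R)-2-[4-(benzyloxy)-3,5-dimethoxyphenyl]-3-(hydroxymethyl)-7-methoxy-2,3-dihydro-1-benzofuran-5-yl]propanoate
Conditions: Bu4NF, THF, 0 °C to rt
Reagents that add atoms: none
Why: Fluoride cleaves the primary silyl ether while the ring B phenol is still benzylated, so no phenoxide that could open the C2–O1 bond through a quinone methide is present.

Step 12
Reactants: 20 benzyl ether
Product: 21 methyl 3-[(2S,3R)-2-(4-hydroxy-3,5-dimethoxyphenyl)-3-(hydroxymethyl)-7-methoxy-2,3-dihydro-1-benzofuran-5-yl]propanoate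
Conditions: H2 (1 atm), 10% Pd/C, EtOAc, rt
Reagents that add atoms: none
Why: Hydrogenolysis of the unhindered primary aryl benzyl ether should be much faster than that of the cyclic secondary C2–O1 benzylic ether, so the reaction is stopped once debenzylation is complete.

Compound list
1 | syringaldehyde | COc1cc(C=O)cc(OC)c1O | starting material
2 | 4-(benzyloxy)-3,5-dimethoxybenzaldehyde | COc1cc(C=O)cc(OC)c1OCc1ccccc1 | intermediate
3 | methyl (tert-butyldimethylsilyloxy)acetate | COC(=O)CO[Si](C)(C)C(C)(C)C | starting material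
4 | ethynyltrimethylsilane | C#C[Si](C)(C)C | starting material
5 | lithium (trimethylsilyl)acetylide | [Li]C#C[Si](C)(C)C | intermediate (not isolated)
6 | 1-(tert-butyldimethylsilyloxy)-4-(trimethylsilyl)but-3-yn-2-one | C[Si](C)(C)C#CC(=O)CO[Si](C)(C)C(C)(C)C | intermediate
7 | (S)-1-(tert-butyldimethylsilyloxy)-4-(trimethylsilyl)but-3-yn-2-ol | C[Si](C)(C)C#C[C@H](O)CO[Si](C)(C)C(C)(C)C | intermediate
8 | (S)-1-(tert-butyldimethylsilyloxy)-4-(trimethylsilyl)but-3-yn-2-yl methanesulfonate | C[Si](C)(C)C#C[C@H](OS(C)(=O)=O)CO[Si](C)(C)C(C)(C)C | intermediate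
9 | (aS)-[4-(tert-butyldimethylsilyloxy)-1-(trimethylsilyl)buta-1,2-dien-1-yl](ethyl)zinc, allene axis (aS), not encoded in the SMILES | CC[Zn]C(=C=CCO[Si](C)(C)C(C)(C)C)[Si](C)(C)C | intermediate (not isolated)
10 | (1S,2R)-1-[4-(benzyloxy)-3,5-dimethoxyphenyl]-2-[(tert-butyldimethylsilyloxy)methyl]-4-(trimethylsilyl)but-3-yn-1-ol (anti) | C[Si](C)(C)C#C[C@H](CO[Si](C)(C)C(C)(C)C)[C@@H](c1cc(OC)c(OCc2ccccc2)c(OC)c1)O | intermediate
11 | trichloroethylene | ClC=C(Cl)Cl | starting material
12 | (E)-1,2-dichlorovinyl ether of 10 | C[Si](C)(C)C#C[C@H](CO[Si](C)(C)C(C)(C)C)[C@@H](c1cc(OC)c(OCc2ccccc2)c(OC)c1)O/C(Cl)=C\Cl | intermediate (not isolated)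
13 | lithium alkynyl ether (lithiated ethynyl ether of 10) | C[Si](C)(C)C#C[C@H](CO[Si](C)(C)C(C)(C)C)[C@@H](c1cc(OC)c(OCc2ccccc2)c(OC)c1)OC#C[Li] | intermediate (not isolated)
14 | triethylsilylethynyl ether of 10 | C[Si](C)(C)C#C[C@H](CO[Si](C)(C)C(C)(C)C)[C@@H](c1cc(OC)c(OCc2ccccc2)c(OC)c1)OC#C[Si](CC)(CC)CC | intermediate
15 | triethylsilylethynyl ether of (1S,2R)-1-[4-(benzyloxy)-3,5-dimethoxyphenyl]-2-[(tert-butyldimethylsilyloxy)methyl]but-3-yn-1-ol (tethered 1,6-diyne) | C#C[C@H](CO[Si](C)(C)C(C)(C)C)[C@@H](c1cc(OC)c(OCc2ccccc2)c(OC)c1)OC#C[Si](CC)(CC)CC | intermediate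
16 | methyl pent-4-ynoate | C#CCCC(=O)OC | starting material
17 | methyl 3-[(2S,3R)-2-[4-(benzyloxy)-3,5-dimethoxyphenyl]-3-[(tert-butyldimethylsilyloxy)methyl]-7-(triethylsilyl)-2,3-dihydro-1-benzofuran-5-yl]propanoate | COC(=O)CCc1cc([Si](CC)(CC)CC)c2c(c1)[C@H](CO[Si](C)(C)C(C)(C)C)[C@@H](c1cc(OC)c(OCc3ccccc3)c(OC)c1)O2 | intermediate
18 | 7-iodo analogue of 17 | COC(=O)CCc1cc(I)c2c(c1)[C@H](CO[Si](C)(C)C(C)(C)C)[C@@H](c1cc(OC)c(OCc3ccccc3)c(OC)c1)O2 | intermediate
19 | 7-methoxy analogue of 17 | COC(=O)CCc1cc(OC)c2c(c1)[C@H](CO[Si](C)(C)C(C)(C)C)[C@@H](c1cc(OC)c(OCc3ccccc3)c(OC)c1)O2 | intermediate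
20 | methyl 3-[(2S,3R)-2-[4-(benzyloxy)-3,5-dimethoxyphenyl]-3-(hydroxymethyl)-7-methoxy-2,3-dihydro-1-benzofuran-5-yl]propanoate | COC(=O)CCc1cc(OC)c2c(c1)[C@H](CO)[C@@H](c1cc(OC)c(OCc3ccccc3)c(OC)c1)O2 | intermediate
21 | methyl 3-[(2S,3R)-2-(4-hydroxy-3,5-dimethoxyphenyl)-3-(hydroxymethyl)-7-methoxy-2,3-dihydro-1-benzofuran-5-yl]propanoate (trans) | COC(=O)CCc1cc(OC)c2c(c1)[C@H](CO)[C@@H](c1cc(OC)c(O)c(OC)c1)O2 | target

Total step count: 12. Longest linear sequence: 11 steps (steps 2 to 12, from 3 and 4 to 21).

Steps most likely to fail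

1. Step 8. Self-trimerisation of 15 or 16 may outrun the cross reaction. Oxidative coupling at the silylated ynol ether may be so slow that thermal rearrangement of the benzylic alkynyl ether takes over. Alkyne 16 may also insert in the opposite sense. The fallback uses only known reactions; it sets out from aldehyde 2 and comes back at 20, building the ring system by an auxiliary-controlled aldol and a cationic ring closure. Methyl 3-(4-hydroxy-3-methoxyphenyl)propanoate F1 (commercial) is brominated ortho to the phenol (NBS, MeCN) to methyl 3-(3-bromo-4-hydroxy-5-methoxyphenyl)propanoate F2 and silylated (i-Pr3SiCl, imidazole) to the triisopropylsilyl ether F3. Negishi coupling with BrZnCH2CO2t-Bu (Pd(dba)2, P(t-Bu)3) gives the tert-butyl arylacetate F4, CF3CO2H frees the arylacetic acid F5, and acylation of (S)-4-benzyl-2-oxazolidinone (t-BuCOCl, Et3N, LiCl) gives the imide F6. Its boron enolate (Bu2BOTf, i-Pr2NEt) adds to 2 to give the Evans syn aldol F7, which fixes C3. LiBH4 removes the auxiliary selectively over the methyl ester to give the diol F8, and Bu4NF frees the phenol diol F9. Catalytic TsOH in CH2Cl2 then ionises the electron-rich benzylic alcohol, and the phenol closes the dihydrofuran ring to the more stable trans isomer, compound 20.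

2. Step 9. Iodination of the electron-rich ring B may compete with ipso substitution at C7, and the acid set free may ionise the C2–O1 bond. The fallback sets out from alcohol 10 and comes back at iodide 18; it changes the placeholder from silicon to germanium, because aryl germanes undergo ipso iodination with N-iodosuccinimide far faster than aryl silanes and without acid. The sequence of step 6 with Et3GeCl as the quench gives the triethylgermylethynyl ether F10. K2CO3 in MeOH removes only the C-SiMe3 group to give the germyl diyne F11, since alkynylgermanes resist methanolysis. Cyclotrimerisation with 16 as in step 8 gives the 7-triethylgermyl dihydrobenzofuran F12, and N-iodosuccinimide in DMF at rt converts it into 18.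

3. Step 5. The anti selectivity may erode with the aromatic aldehyde, and the propargylzinc isomer of 9 may lose silanolate by β-elimination. The fallback sets out from alcohol 7 and comes back at 10; it replaces the transient zinc species by an isolable allenylboronate that has no such elimination path. Alcohol 7 is converted into its methyl carbonate F13 (ClCO2Me, pyridine). Copper-catalysed anti SN2′ borylation (CuCl, NaO-t-Bu, Xantphos, B2pin2, THF) gives the (aR)-allenyl pinacolboronate F14 with transfer of chirality. F14 adds to aldehyde 2 through a closed six-membered transition state (toluene, 60 °C) to give the same anti alcohol 10.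

Further compounds
F1 | step 8 | methyl 3-(4-hydroxy-3-methoxyphenyl)propanoate (commercial starting material) | COC(=O)CCc1ccc(O)c(OC)c1
F2 | step 8 | methyl 3-(3-bromo-4-hydroxy-5-methoxyphenyl)propanoate | COC(=O)CCc1cc(Br)c(O)c(OC)c1
F3 | step 8 | methyl 3-[3-bromo-5-methoxy-4-(triisopropylsilyloxy)phenyl]propanoate | COC(=O)CCc1cc(Br)c(O[Si](C(C)C)(C(C)C)C(C)C)c(OC)c1
F4 | step 8 | tert-butyl 2-[3-methoxy-5-(3-methoxy-3-oxopropyl)-2-(triisopropylsilyloxy)phenyl]acetate | COC(=O)CCc1cc(CC(=O)OC(C)(C)C)c(O[Si](C(C)C)(C(C)C)C(C)C)c(OC)c1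
F5 | step 8 | 2-[3-methoxy-5-(3-methoxy-3-oxopropyl)-2-(triisopropylsilyloxy)phenyl]acetic acid | COC(=O)CCc1cc(CC(=O)O)c(O[Si](C(C)C)(C(C)C)C(C)C)c(OC)c1
F6 | step 8 | (S)-4-benzyl-3-(arylacetyl)oxazolidin-2-one from F5 | O=C1OC[C@H](Cc2ccccc2)N1C(=O)Cc1cc(CCC(=O)OC)cc(OC)c1O[Si](C(C)C)(C(C)C)C(C)C
F7 | step 8 | (2S,3S) syn aldol adduct of F6 and 2 | O=C1OC[C@H](Cc2ccccc2)N1C(=O)[C@@H](c1cc(CCC(=O)OC)cc(OC)c1O[Si](C(C)C)(C(C)C)C(C)C)[C@H](O)c1cc(OC)c(OCc2ccccc2)c(OC)c1
F8 | step 8 | (1S,2R)-1,2-diarylpropane-1,3-diol, ring A phenol as triisopropylsilyl ether | OC[C@@H](c1cc(CCC(=O)OC)cc(OC)c1O[Si](C(C)C)(C(C)C)C(C)C)[C@H](O)c1cc(OC)c(OCc2ccccc2)c(OC)c1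
F9 | step 8 | (1S,2R)-1,2-diarylpropane-1,3-diol with free ring A phenol | OC[C@@H](c1cc(CCC(=O)OC)cc(OC)c1O)[C@H](O)c1cc(OC)c(OCc2ccccc2)c(OC)c1
F10 | step 9 | triethylgermylethynyl ether of 10 | C[Si](C)(C)C#C[C@H](CO[Si](C)(C)C(C)(C)C)[C@@H](c1cc(OC)c(OCc2ccccc2)c(OC)c1)OC#C[Ge](CC)(CC)CC
F11 | step 9 | triethylgermyl analogue of diyne 15 | C#C[C@H](CO[Si](C)(C)C(C)(C)C)[C@@H](c1cc(OC)c(OCc2ccccc2)c(OC)c1)OC#C[Ge](CC)(CC)CC
F12 | step 9 | 7-triethylgermyl analogue of 17 | COC(=O)CCc1cc([Ge](CC)(CC)CC)c2c(c1)[C@H](CO[Si](C)(C)C(C)(C)C)[C@@H](c1cc(OC)c(OCc3ccccc3)c(OC)c1)O2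
F13 | step 5 | (S)-1-(tert-butyldimethylsilyloxy)-4-(trimethylsilyl)but-3-yn-2-yl methyl carbonate | C[Si](C)(C)C#C[C@H](OC(=O)OC)CO[Si](C)(C)C(C)(C)C
F14 | step 5 | (aR)-2-[4-(tert-butyldimethylsilyloxy)-1-(trimethylsilyl)buta-1,2-dien-1-yl]-4,4,5,5-tetramethyl-1,3,2-dioxaborolane, allene axis (aR), not encoded in the SMILES | CC1(C)OB(OC1(C)C)C(=C=CCO[Si](C)(C)C(C)(C)C)[Si](C)(C)C
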